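The vessel is what I change here: the same charge of Z and E sits in a closed flask, enters a flask by slow feed, or passes through a stirred tank with a short or a long stay.

| flask | Z | E | remark | time |
|---|---|---|---|---|
| Friday's | 0.050 M | 1 mM | run made earlier |  |
| Wednesday's | 0.025 M | 1 mM | run made earlier |  |
| Sunday's | 0.038 M | 1 mM | run made earlier |  |
| Tuesday's | 0.050 M | 1.5 mM | run made earlier |  |
| midnight | 0.050 M (fed, over 12.0 d) | 1.00 mM | all but Z at the start; Z goes in evenly over 12.0 d, the run ends at 12 d | 12 d |
| winter | 0.050 M | 1.00 mM | everything together in a closed stirred flask, run for 12 d | 12 d |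
| autumn | 0.050 M | 1.00 mM | one stirred flow tank at steady state, fed with the mixture as stated, mean residence time 12 d |  |
| spring | 0.050 M | 1.00 mM | a single well-mixed tank run continuously and read at steady state, 120 d in it on average |  |

| run | time / d | X / % | Q / % |
|---|---|---|---|
| Friday's | 1.04 | 13.7 | 4.7 |
| Friday's | 2.00 | 13.0 | 4.4 |
| Friday's | 5.00 | 13.6 | 3.8 |
| Friday's | 12.0 | 11.5 | 3.5 |
| Wednesday's | 0.833 | 13.8 | 4.3 |
| Wednesday's | 2.50 | 13.8 | 4.3 |
| Wednesday's | 5.00 | 12.4 | 3.9 |
| Wednesday's | 8.00 | 12.1 | 4.1 |
| Sunday's | 1.67 | 14.0 | 4.5 |
| Sunday's | 4.00 | 13.5 | 4.3 |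
| Sunday's | 5.00 | 12.7 | 4.9 |
| Sunday's | 8.00 | 12.9 | 3.6 |
| Tuesday's | 1.67 | 13.2 | 4.0 |
| Tuesday's | 4.00 | 13.1 | 4.2 |
| Tuesday's | 5.00 | 13.2 | 4.0 |
| Tuesday's | 8.00 | 11.9 | 3.6 |

(readings scatter by 0.3 percentage points)

- the set-up with the highest share of X in all that became X or Q or J, at the outlet or at the end ("none" if the first two lie within 2 percentage points) (midnight / winter / autumn / spring / none)
- share of X in all that became X or Q or J, at the outlet or at the end, midnight
- share of X in all that became X or Q or J, at the outlet or at the end, winter
- share of X in all that became X or Q or J, at the outlet or at the end, autumn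
- share of X in all that became X or Q or J, at the outlet or at the end, spring

- the stated concentrations are those of everything mixed, before any reaction; amounts are the same in each set-up
- steps thought possible: Z <-> X; X <-> Q; Q <-> Z; X -> J; Z + E -> G
- the feed brings no volume worth counting
- the earlier runs were made in a closed, stirred flask

In the earlier closed runs X and Q stand on a plateau by the first reading, on average 13.7 % and 4.38 % of the Z charged, so I read Z, X and Q as one pool in first-order pre-equilibrium that leaks slowly into J. Friday's X plus Q gives a leak of 0.01864 d⁻¹, whose time is far longer than the first reading. Multiplying by the stay in winter's closed flask gives 0.224, so exp(−N) of the pool remains. With f left, X and Q are their plateaus times f, and J is the remaining 1 − f, since the charge of E is 2.00 % of Z's, less than the pool lost. Winter's share is then 31.7 %.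

The weak link is that leak, a fall of 3.4 percentage points between readings that each scatter by 0.3 points. Wednesday's, Sunday's and Tuesday's runs give 0.01547 d⁻¹, 0.01807 d⁻¹ and 0.01644 d⁻¹, so the mean leak is 0.01716 d⁻¹. The drain number, this leak times the mean stay of the pool, is 0.206 for winter. A tank leaves 1/(1 + N), and midnight's evenly fed Z stays on average half the run. My shares are midnight 47.3 %, winter 33.4 %, autumn 35.4 % and spring 6.11 %.

The forecast, holding that “Z, X and Q equilibrate within a day”, names midnight with 49.5 %, 35.3 %, 37.1 % and 6.6 %, and its winter share stands above mine.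

The flask gives midnight, with 48.4 %, 33.8 %, 35.9 % and 6.25 %.

    Z ⇌ X (K = 0.180, k = 1.30 h⁻¹)
    X ⇌ Q (K = 0.320, k = 0.0460 h⁻¹)
    Q ⇌ Z (k = 0.150 h⁻¹)
    X → J (k = 0.00510 h⁻¹)
    Z + E → G (k = 6.20 M⁻¹ h⁻¹)

The turning of X into J is the largest single effect on the gap between spring and midnight: with that step taken away, spring's share minus midnight's goes from −42 points to −0.2 points. The drain number for spring's stay is 2.06, which puts X at 4.47 % of the Z charged, and the flask holds 4.54 %. For midnight left to 120 d, the mean stay is that time less half the feeding time, so the share comes to 2.19 %, and the simulated run stands at 2.15 %.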